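The route rests on cutting the C2–C3 bond of the five-membered oxygen ring (O1, C2, C3, C3a, C7a). C2 is a benzylic carbon on O1 and C3 hangs on C3a of the six-membered ring, so C3 can be made a rhodium carbene flanked by aryl and ester while C2–H is an ether-activated benzylic C–H bond. One insertion closes this ring and fixes C2 and C3, cis and in absolute sense. The precursor is an aryldiazoacetate whose ortho oxygen bears the 3,4,5-trimethoxybenzyl group. Afterwards the ester is taken down to the C3 methyl group and the freed phenol is allylated at C3a, para to O6, to give the dienone.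

Key step: step 6

Remark: benzofuran numbering is used for the core throughout (O1, C2, C3, C3a, C4 to C7, C7a); the target is the (2R,3S,3aS) isomer, with 2-aryl and 3-methyl cis and the 3a-allyl group on the opposite face.
Assumption: Rh2(S-PTTL)4 is taken to select the benzylic hydrogen that leads to the (2R,3S) ester; should the sense prove opposite, the mirror-image catalyst Rh2(R-PTTL)4 is used and nothing else changes.

Step 1
Reactants: 1 isovanillin
Product: 2 4-methoxy-3-(triisopropylsilyloxy)benzaldehyde
Conditions: i-Pr3SiCl (1.1 equiv), imidazole (2.2 equiv), DMF, 25 °C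
Reagents that add atoms: triisopropylsilyl chloride, CC(C)[Si](Cl)(C(C)C)C(C)C
Why: Imidazole-mediated silyl ether formation at the only hydroxyl group; the bulky triisopropylsilyl ether is chosen because it should survive carbonate, hydride reagents and both metal-catalysed steps and leave later under fluoride without acid.

Step 2
Reactants: 2 4-methoxy-3-(triisopropylsilyloxy)benzaldehyde
Product: 4 4-methoxy-3-(triisopropylsilyloxy)phenol, via aryl formate 3 (not isolated)
Conditions: mCPBA (1.3 equiv), CH2Cl2, 0 to 25 °C; aqueous NaHCO3 wash; then K2CO3 (0.1 equiv), MeOH, 0 °C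
Reagents that add atoms: 3-chloroperoxybenzoic acid, OOC(=O)c1cccc(Cl)c1
Why: Baeyer–Villiger oxidation of the electron-rich aryl aldehyde (Dakin-type) moves the aryl group to oxygen, and brief catalytic methanolysis of the formate frees the phenol without the alkaline peroxide that would cleave the silyl ether.

Step 3
Reactants: 4 4-methoxy-3-(triisopropylsilyloxy)phenol
Product: 5 2-iodo-4-methoxy-5-(triisopropylsilyloxy)phenol
Conditions: NIS (1.05 equiv), MeCN, −10 to 0 °C, dark
Reagents that add atoms: N-iodosuccinimide, IN1C(=O)CCC1=O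
Why: Electrophilic aromatic iodination of the free phenol should go ortho to OH and para to the silyloxy group, since the other ortho position lies between OH and the bulky silyloxy group; this carbon becomes C3a.

Step 4
Reactants: 5 2-iodo-4-methoxy-5-(triisopropylsilyloxy)phenol; 6 3,4,5-trimethoxybenzyl chloride
Product: 7 [4-iodo-2-methoxy-5-(3,4,5-trimethoxybenzyloxy)phenoxy]triisopropylsilane
Conditions: K2CO3 (1.5 equiv), NaI (0.1 equiv), acetone, 50 °C
Reagents that add atoms: none
Why: Williamson ether synthesis (iodide-catalysed SN2 of the phenoxide on the benzylic chloride), placed after the iodination so that the electron-rich trimethoxyphenyl ring never meets the iodinating agent.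

Step 5
Reactants: 7 [4-iodo-2-methoxy-5-(3,4,5-trimethoxybenzyloxy)phenoxy]triisopropylsilane; 8 ethyl diazoacetate
Product: 9 ethyl 2-diazo-2-[5-methoxy-4-(triisopropylsilyloxy)-2-(3,4,5-trimethoxybenzyloxy)phenyl]acetate
Conditions: Pd(PPh3)4 (5 mol %), Ag2CO3 (0.5 equiv), Et3N (1.3 equiv), toluene, 25 °C
Reagents that add atoms: none
Why: Palladium-catalysed cross-coupling of an aryl iodide with an acceptor diazo ester with retention of the diazo group (oxidative addition, silver-assisted transfer of the diazoacetate carbon to palladium, reductive elimination), run at room temperature so that the product should not lose N2.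

Step 6
Reactants: 9 ethyl 2-diazo-2-[5-methoxy-4-(triisopropylsilyloxy)-2-(3,4,5-trimethoxybenzyloxy)phenyl]acetate
Product: 10 ethyl (2R,3S)-5-methoxy-6-(triisopropylsilyloxy)-2-(3,4,5-trimethoxyphenyl)-2,3-dihydro-1-benzofuran-3-carboxylate (2-aryl and 3-ester cis)
Conditions: Rh2(S-PTTL)4 (dirhodium tetrakis[N-phthaloyl-(S)-tert-leucinate], 1 mol %), toluene, −78 °C, slow addition of 9
Reagents that add atoms: none
Why: At the dirhodium centre 9 loses N2 and becomes a metal carbene at C3 that is stabilised by the aryl donor and the ester acceptor; this carbene takes up one benzylic C–H bond of the OCH2Ar group through a three-centre transition state with partial hydride shift and so forms the C2–C3 bond. The closest known reaction type is the intramolecular C–H insertion of 2-(benzyloxy)aryl diazoacetates under chiral dirhodium tetracarboxylates, which gives cis-2-aryl-2,3-dihydrobenzofuran-3-carboxylates. The five-membered oxygen ring (O1, C2, C3, C3a, C7a) closes by 1,5-insertion, the carbene carbon bonding to the fifth atom of the chain through a five-membered cyclic transition state. C2 is fixed by which of the two enantiotopic benzylic hydrogens is replaced, a choice made by the chiral N-phthaloyl-tert-leucinate ligand sphere, and C3 is fixed in the same event because the compact transition state keeps ester and aryl on one face, so that the cis isomer is the kinetic product. The step needs 1,5-insertion to outrun carbene dimerisation and attack on the trimethoxyphenyl ring: the lone pairs of O1 and the electron-rich aryl group weaken exactly this C–H bond, the ortho tether holds it beside the carbene, and slow addition at −78 °C keeps the free diazo compound scarce. No base is present, so the epimerisable C3–H of 10 is not touched.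

Step 7
Reactants: 10 ethyl (2R,3S)-5-methoxy-6-(triisopropylsilyloxy)-2-(3,4,5-trimethoxyphenyl)-2,3-dihydro-1-benzofuran-3-carboxylate
Product: 11 [(2R,3R)-5-methoxy-6-(triisopropylsilyloxy)-2-(3,4,5-trimethoxyphenyl)-2,3-dihydro-1-benzofuran-3-yl]methanol (cis retained; the descriptor at C3 changes only by priority)
Conditions: i-Bu2AlH (2.5 equiv), CH2Cl2, −78 °C; aqueous potassium sodium tartrate
Reagents that add atoms: none
Why: Ester reduction by a Lewis-acidic, non-basic aluminium hydride at low temperature should reach the primary alcohol without deprotonating C3, so the cis relation is kept.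

Step 8
Reactants: 11 [(2R,3R)-5-methoxy-6-(triisopropylsilyloxy)-2-(3,4,5-trimethoxyphenyl)-2,3-dihydro-1-benzofuran-3-yl]methanol
Product: 12 [(2R,3R)-5-methoxy-6-(triisopropylsilyloxy)-2-(3,4,5-trimethoxyphenyl)-2,3-dihydro-1-benzofuran-3-yl]methyl methanesulfonate
Conditions: MeSO2Cl (1.2 equiv), Et3N (1.5 equiv), CH2Cl2, 0 °C
Reagents that add atoms: methanesulfonyl chloride, CS(Cl)(=O)=O
Why: Sulfonylation of the primary alcohol (mesylate formation); C3 no longer stands next to a carbonyl group, so the amine base cannot epimerise it.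

Step 9
Reactants: 12 [(2R,3R)-5-methoxy-6-(triisopropylsilyloxy)-2-(3,4,5-trimethoxyphenyl)-2,3-dihydro-1-benzofuran-3-yl]methyl methanesulfonate
Product: 13 triisopropyl{[(2R,3S)-5-methoxy-3-methyl-2-(3,4,5-trimethoxyphenyl)-2,3-dihydro-1-benzofuran-6-yl]oxy}silane
Conditions: LiBHEt3 (2.5 equiv), THF, 0 to 25 °C
Reagents that add atoms: none
Why: SN2 displacement of the primary mesylate by hydride from the strongly nucleophilic, weakly basic triethylborohydride should give the C3 methyl group without touching C2 or C3.

Step 10
Reactants: 13 triisopropyl{[(2R,3S)-5-methoxy-3-methyl-2-(3,4,5-trimethoxyphenyl)-2,3-dihydro-1-benzofuran-6-yl]oxy}silane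
Product: 14 (2R,3S)-5-methoxy-3-methyl-2-(3,4,5-trimethoxyphenyl)-2,3-dihydro-1-benzofuran-6-ol
Conditions: Bu4NF (1.1 equiv), AcOH (1.1 equiv), THF, 0 °C, under argon
Reagents that add atoms: none
Why: Fluoride-induced cleavage of the aryl silyl ether, buffered so that the electron-rich phenoxide is not left open to air oxidation and no acid reaches the acid-labile benzylic C2–O1 bond.

Step 11
Reactants: 14 (2R,3S)-5-methoxy-3-methyl-2-(3,4,5-trimethoxyphenyl)-2,3-dihydro-1-benzofuran-6-ol; 15 allyl methyl carbonate
Product: 17 (2R,3S,3aS)-3a-allyl-5-methoxy-3-methyl-2-(3,4,5-trimethoxyphenyl)-3,3a-dihydro-1-benzofuran-6(2H)-one, via allyl aryl ether 16 (not isolated)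
Conditions: Pd(PPh3)4 (5 mol %), toluene, 25 °C then 60 °C, under argon
Reagents that add atoms: none
Why: Proposed new method: zerovalent palladium ionises 15 to a π-allylpalladium cation and methoxide (with loss of CO2), the phenoxide of 14 is first allylated at oxygen to 16, and because the same catalyst re-ionises allyl aryl ethers the allyl group can be passed on to carbon; bonding at C3a, which is para to O6 and ortho to O1, gives at once a cross-conjugated dienone that is also a vinylogous ester and needs no tautomerisation, and the allyl unit should enter on the face opposite the cis C3-methyl/C2-aryl pair, which sets C3a as S; the closest known reaction types are the palladium-catalysed intermolecular allylic dearomatisation of 1-substituted 2-naphthols and the intramolecular ipso-Friedel–Crafts allylic alkylation of para-substituted phenols, and what is new is an intermolecular para attack on a phenol whose ortho carbon C7 is free.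

Compound list
1 | isovanillin (3-hydroxy-4-methoxybenzaldehyde) | COc1ccc(C=O)cc1O | starting material
2 | 4-methoxy-3-(triisopropylsilyloxy)benzaldehyde | COc1ccc(C=O)cc1O[Si](C(C)C)(C(C)C)C(C)C | intermediate
3 | 4-methoxy-3-(triisopropylsilyloxy)phenyl formate | COc1ccc(OC=O)cc1O[Si](C(C)C)(C(C)C)C(C)C | intermediate
4 | 4-methoxy-3-(triisopropylsilyloxy)phenol | COc1ccc(O)cc1O[Si](C(C)C)(C(C)C)C(C)C | intermediate
5 | 2-iodo-4-methoxy-5-(triisopropylsilyloxy)phenol | COc1cc(I)c(O)cc1O[Si](C(C)C)(C(C)C)C(C)C | intermediate
6 | 3,4,5-trimethoxybenzyl chloride | COc1cc(CCl)cc(OC)c1OC | starting material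
7 | [4-iodo-2-methoxy-5-(3,4,5-trimethoxybenzyloxy)phenoxy]triisopropylsilane | COc1cc(I)c(OCc2cc(OC)c(OC)c(OC)c2)cc1O[Si](C(C)C)(C(C)C)C(C)C | intermediate
8 | ethyl diazoacetate | CCOC(=O)C=[N+]=[N-] | starting material
9 | ethyl 2-diazo-2-[5-methoxy-4-(triisopropylsilyloxy)-2-(3,4,5-trimethoxybenzyloxy)phenyl]acetate | CCOC(=O)C(=[N+]=[N-])c1cc(OC)c(O[Si](C(C)C)(C(C)C)C(C)C)cc1OCc1cc(OC)c(OC)c(OC)c1 | intermediate
10 | ethyl (2R,3S)-5-methoxy-6-(triisopropylsilyloxy)-2-(3,4,5-trimethoxyphenyl)-2,3-dihydro-1-benzofuran-3-carboxylate (cis) | COc1cc2c(cc1O[Si](C(C)C)(C(C)C)C(C)C)O[C@@H](c1cc(OC)c(OC)c(OC)c1)[C@H]2C(=O)OCC | intermediate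
11 | [(2R,3R)-5-methoxy-6-(triisopropylsilyloxy)-2-(3,4,5-trimethoxyphenyl)-2,3-dihydro-1-benzofuran-3-yl]methanol (cis) | COc1cc2c(cc1O[Si](C(C)C)(C(C)C)C(C)C)O[C@@H](c1cc(OC)c(OC)c(OC)c1)[C@H]2CO | intermediate
12 | [(2R,3R)-5-methoxy-6-(triisopropylsilyloxy)-2-(3,4,5-trimethoxyphenyl)-2,3-dihydro-1-benzofuran-3-yl]methyl methanesulfonate (cis) | COc1cc2c(cc1O[Si](C(C)C)(C(C)C)C(C)C)O[C@@H](c1cc(OC)c(OC)c(OC)c1)[C@H]2COS(C)(=O)=O | intermediate
13 | triisopropyl{[(2R,3S)-5-methoxy-3-methyl-2-(3,4,5-trimethoxyphenyl)-2,3-dihydro-1-benzofuran-6-yl]oxy}silane (cis) | COc1cc2c(cc1O[Si](C(C)C)(C(C)C)C(C)C)O[C@@H](c1cc(OC)c(OC)c(OC)c1)[C@H]2C | intermediate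
14 | (2R,3S)-5-methoxy-3-methyl-2-(3,4,5-trimethoxyphenyl)-2,3-dihydro-1-benzofuran-6-ol (cis) | COc1cc2c(cc1O)O[C@@H](c1cc(OC)c(OC)c(OC)c1)[C@H]2C | intermediate
15 | allyl methyl carbonate | C=CCOC(=O)OC | starting material
16 | (2R,3S)-6-(allyloxy)-5-methoxy-3-methyl-2-(3,4,5-trimethoxyphenyl)-2,3-dihydro-1-benzofuran | COc1cc2c(cc1OCC=C)O[C@@H](c1cc(OC)c(OC)c(OC)c1)[C@H]2C | intermediate
17 | (2R,3S,3aS)-3a-allyl-5-methoxy-3-methyl-2-(3,4,5-trimethoxyphenyl)-3,3a-dihydro-1-benzofuran-6(2H)-one (CNP0197140.1) | C=CC[C@]12C=C(OC)C(=O)C=C1O[C@@H](c1cc(OC)c(OC)c(OC)c1)[C@H]2C | target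

Total step count: 11
Longest linear sequence: 11 steps (1 to 17)

Steps most likely to fail

Step 11. The allyl group may stay on oxygen, or be delivered to the open ortho carbon C7, where loss of a proton restores the aromatic ring and makes that path irreversible. Overheating may also move the allyl group from C3a to C7 by a [3,3] shift followed by rearomatisation. The fallback uses known reaction types in which C7 cannot be reached. It sets out from phenol 14, which is oxidised with NaIO4 in aqueous acetonitrile, with loss of the O-methyl group, to (2R,3S)-3-methyl-2-(3,4,5-trimethoxyphenyl)-2,3-dihydro-1-benzofuran-5,6-dione F1. Allylindium (In, allyl bromide, DMF, 0 °C) should add 1,2 to the C5 carbonyl, the C6 carbonyl being deactivated as a vinylogous ester, to give the 5-allyl-5-hydroxy dienone F2. KH and 18-crown-6 in THF should then trigger an anionic oxy-Cope shift from C5 across C4 to C3a, and acidification gives the 3a-allyl-5-hydroxy dienone F3. O-Methylation (MeI, K2CO3, acetone) comes back to the route at 17. The price is that C3a follows the C5 configuration of F2, which the distant C2 and C3 centres bias only weakly, so the C3a epimer would have to be removed by chromatography.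

Step 6. The catalyst may discriminate poorly between the two enantiotopic benzylic hydrogens, or the insertion may drift into a stepwise hydride-transfer path that erodes the cis relation, because the trimethoxybenzyl ether is a better hydride donor than a plain benzyl ether. The fallback moves the control from the catalyst to a covalently bound auxiliary and sets out from iodide 7. The pantolactone enantiomer that delivers the (2R,3S) ester is converted with glyoxylic acid chloride tosylhydrazone and Et3N into the pantolactonyl diazoacetate F4, which is coupled with 7 under the conditions of step 5 to the pantolactonyl aryldiazoacetate F5. Insertion under Rh2(S-PTTL)4 or its mirror image, whichever pairing is matched, gives diastereomers that can be separated by chromatography or crystallisation, and the (2R,3S) pantolactonyl ester F6 is carried on. Reduction with excess i-Bu2AlH at −78 °C removes the auxiliary and comes back to the route at alcohol 11.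

Step 5. Oxidative addition at the electron-rich carbon–iodine bond flanked by the benzyloxy group may be slow, which leaves time for palladium-induced loss of N2 from the diazo ester (carbene dimerisation, azine formation). The fallback separates carbon–carbon bond formation from introduction of the diazo group and sets out from iodide 7. A Negishi-type coupling with the Reformatsky reagent BrZnCH2CO2Et (Pd2(dba)3, XPhos, THF, 50 °C) should give the arylacetate F7. Regitz diazo transfer with 4-acetamidobenzenesulfonyl azide and DBU in MeCN at 0 to 25 °C comes back to the route at 9.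

Further compounds
F1 | step 11 | (2R,3S)-3-methyl-2-(3,4,5-trimethoxyphenyl)-2,3-dihydro-1-benzofuran-5,6-dione | O=C1C=C2C(=CC1=O)O[C@@H](c1cc(OC)c(OC)c(OC)c1)[C@H]2C
F2 | step 11 | (2R,3S)-5-allyl-5-hydroxy-3-methyl-2-(3,4,5-trimethoxyphenyl)-2,3-dihydro-1-benzofuran-6(5H)-one, both C5 epimers | C=CCC1(O)C=C2C(=CC1=O)O[C@@H](c1cc(OC)c(OC)c(OC)c1)[C@H]2C
F3 | step 11 | (2R,3S,3aS)-3a-allyl-5-hydroxy-3-methyl-2-(3,4,5-trimethoxyphenyl)-3,3a-dihydro-1-benzofuran-6(2H)-one | C=CC[C@]12C=C(O)C(=O)C=C1O[C@@H](c1cc(OC)c(OC)c(OC)c1)[C@H]2C
F4 | step 6 | 4,4-dimethyl-2-oxooxolan-3-yl 2-diazoacetate (one enantiomer; pantolactone configuration not encoded in the SMILES of F4 to F6) | CC1(C)COC(=O)C1OC(=O)C=[N+]=[N-]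
F5 | step 6 | 4,4-dimethyl-2-oxooxolan-3-yl 2-diazo-2-[5-methoxy-4-(triisopropylsilyloxy)-2-(3,4,5-trimethoxybenzyloxy)phenyl]acetate | CC1(C)COC(=O)C1OC(=O)C(=[N+]=[N-])c1cc(OC)c(O[Si](C(C)C)(C(C)C)C(C)C)cc1OCc1cc(OC)c(OC)c(OC)c1
F6 | step 6 | 4,4-dimethyl-2-oxooxolan-3-yl (2R,3S)-5-methoxy-6-(triisopropylsilyloxy)-2-(3,4,5-trimethoxyphenyl)-2,3-dihydro-1-benzofuran-3-carboxylate | COc1cc2c(cc1O[Si](C(C)C)(C(C)C)C(C)C)O[C@@H](c1cc(OC)c(OC)c(OC)c1)[C@H]2C(=O)OC1C(=O)OCC1(C)C
F7 | step 5 | ethyl 2-[5-methoxy-4-(triisopropylsilyloxy)-2-(3,4,5-trimethoxybenzyloxy)phenyl]acetate | CCOC(=O)Cc1cc(OC)c(O[Si](C(C)C)(C(C)C)C(C)C)cc1OCc1cc(OC)c(OC)c(OC)c1
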